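The closed vessel holds Q, D, E and a trace of the catalyst X, and the flasks differ in temperature.

the same everywhere: Q 23 mM; D 46.0 mM; E 4.60 mM; X 13 µM; time 4.0 d
- elm: temperature 100 °C
- alder: temperature 85 °C
- oak: temperature 70 °C
- birch: at 70 °C until 50 h, from then on at 100 °C

    Q + D + X → X + Z (k1 = 1.6 × 10⁶ M⁻² h⁻¹, Ea1 = 40.0 kJ mol⁻¹)
    Q + E → Q.E (k2 = 24 M⁻¹ h⁻¹, Ea2 = 62.0 kJ mol⁻¹)
    D + Z → D.Z (k3 = 1.6 M⁻¹ h⁻¹, Ea3 = 82.0 kJ mol⁻¹)
    (constants at 70 °C)

- all constants are for 70 °C and move with temperature by the activation energies

* the best flask by amount of Z, in percent of the Q charged; "all alike" if 1.5 percentage points covers them all (elm / alder / oak / birch / all alike)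
* amount of Z at the end, in percent of the Q charged, elm
* amount of Z at the end, in percent of the Q charged, alder
* amount of Z at the end, in percent of the Q charged, oak
* amount of Z at the end, in percent of the Q charged, birch

Q is the limiting reagent, and D is charged at twice Q, which makes the symmetric case the zero of the scale: each Z formed costs one D, and each Z destroyed costs another, so c_D − c_Z starts from 0 mM once the charge is balanced against these two steps. Each Q taken by E costs one Z and spares one D, which moves that difference up by two. In oak the start rates give E a side share (the selectivity between the two steps that take Q) of 10.3%. If that share holds, Q.E reaches 2.38 mM, and the difference becomes 4.76 mM: this is the surplus, c_D − c_Z, which the third step leaves unchanged.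

The oak curve of Z can now be drawn. It leaves zero at 22.0 mM h⁻¹, and Q has a half-life near 0.650 h, so the knee comes within hours, near 20.6 mM. After the knee, the ratio r = c_Z/c_D starts at 0.812 and falls exponentially with time constant 131 h, one over k3 times the surplus, while c_Z = S·r/(1 − r). A positive surplus sends c_Z towards zero and c_D towards S. At the end of oak, r is 0.391, so c_Z is 3.06 mM, or 13.3% of the Q charged.

Birch changes temperature 77.0 half-lives of Q after the start, so it keeps oak's surplus, but its hot stretch runs at ten times k3. That gives 0.342%. In elm the side share from the start rates is 17.7%, but that is a figure for the start and need not hold as c_E falls, so this rough reckoning takes oak's surplus for elm as well. The time constant is then 13.0 h, which leaves about 0.0106%. So oak leads. This reckoning stops short of alder.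

The forecast names oak as best, with 0.001% for elm, 1% for alder, 13.5% for oak and 0.35% for birch, on the ground that leftover D is “only slightly in excess of Z”. Its elm figure stands below this rough reckoning.

The simulation gives oak as best, with 0% for elm, 1.10% for alder, 13.5% for oak and 0.364% for birch, so the forecast holds on every count. In oak the first step had 100% of its turnover behind it at 2.00 d, and the step from Q and E had >99.9% behind it at 0.800 d. The step from D and Z then kept turning Z into D.Z, taking Z from 27.2% at 2.00 d to 13.5% at 4.00 d, with c_D − c_Z reading 4.68 mM at that end, against the surplus of 4.76 mM.

Oak charged with 28 mM of D has a side share of 15.9% and a surplus of −10.7 mM, negative, so c_Z now runs towards 10.7 mM instead of zero, and the same ratio, rising this time, gives 50.8% of the Q charged at the end. The simulated flask reads 51.2%.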